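## Structural features

Atom labels follow caryophyllane numbering: C1–C11 for the bicycle (C1/C9 ring fusion, C10 the cyclobutane CH2, C11 the quaternary carbon) and C1'–C4' for the carbons of the peroxide ring.

- The core is a bicyclo[7.2.0]undecane: ring A is the cyclobutane C1–C9–C10–C11 and ring B the nine-membered ring C1…C9. The two are trans-fused, with an exocyclic methylene on C8 and a trisubstituted epoxide at C4–C5.
- C11 is quaternary. It carries a methyl group cis to the C2 chain on C1 and, trans to that chain, the anomeric carbon C1' of ring C, a 3-hydroxy-3,6-dihydro-1,2-dioxin whose C4' bears a methyl and a hydroxymethyl group.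
- C9, C1, C11 and C1' are contiguous stereocentres. C4/C5 and C4' are insulated from them, C4' by the O–O bond and the ring alkene.
- Fragile elements are the O–O bond (reductants, low-valent metals), the peroxy-hemiketal at C1' (ring–chain equilibrium, hence epimerisable), the epoxide and its strained E-cyclononene precursor (acid), and the exocyclic alkene.
- The real difficulty is threefold: the fully substituted C11 inside a four-membered ring with a defined relationship to C1, the medium ring, and the remote C4' that no centre of the core can control.
- The key step exploits ring A: C1 and C11 carry exactly the substituent pattern of an E-2-methylallylic alkene, and C9 can start life as a carbonyl carbon, so ring A maps onto an alkene plus a ketene equivalent.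
- The bicyclic core has the (1S,9R) configuration, i.e. the mirror image of the common caryophyllene oxide skeleton, so all analogies to that series are used in the enantiomeric sense.

## Logic of the disconnections

**39 ⇒ 38.** The two C–O bonds of the C4–C5 oxirane are cut first. The epoxide is the most acid-labile group and should meet no later reagent. The gain is a diene whose chemistry is that of a simple E-cyclononene. The forward step must pick one of three alkenes and one of two faces.

**38 ⇒ 36 (through 37).** The C1'–OH bond and the primary O–H are traced back to C1'–OMe and O–Si. This stores the hemiketal as a stable mixed peroxyketal through the ring closure. The forward step must hydrolyse a ketal next to an O–O bond without harming the strained alkene, and it relies on equilibration at C1'.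

**36 ⇒ 35.** The C2'=C3' bond of ring C is cut. A ring closure guarantees the cis alkene and leaves the O–O bond untouched. The precursor is acyclic at the peroxide. The forward step needs a catalyst that engages two hindered vinyl groups and ignores the two core alkenes.

**35 ⇒ 28 + 34.** The C1'–O(peroxide) bond is cut. This is the convergent cut: the core and the O–O/C4' fragment are made separately, and C4' is bought as reagent-controlled chirality. The forward step must add a hydroperoxide to C1' under mild acid without conjugate addition and without ionising C4'.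

**34 ⇒ 32 ⇒ 31 ⇒ 29.** The C4'–OO bond is cut back to an oxirane, and the vinyl group back to a hydroxymethyl group. A 2,2-disubstituted epoxide of known configuration is available from the chiral pool of asymmetric epoxidation products. The forward opening must occur at the tertiary allylic carbon with inversion, and the two OH functions of 32 must be told apart.

**28 ⇒ 27 ⇒ 26 ⇒ 25.** The C1'–C2' bond is cut (alkynyl addition to an aldehyde), followed by O-methylation and a 1,3-hydrogen shift. This reaches the vinyl peroxyketal oxidation level without ever making a vinyl ketone. The forward sequence needs a base-mediated isomerisation that the C8 methylene survives.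

**25 ⇒ 24 ⇒ 23 ⇒ 22.** These are oxidation-state and protecting-group changes at C1' and the C8=CH2 bond (carbonyl olefination). The C8 ketone is the handle that closed ring B. The olefination must not epimerise C9 irreversibly, which the thermodynamic preference for trans fusion secures.

**22 ⇒ 21 ⇒ 20.** The C7–S bond and then the C6–C7 bond of ring B are cut. The nine-membered ring is opened to a chain that carries an allylic leaving group and a doubly stabilised carbanion. The forward closure must choose the CH2 terminus of an allyl unit, keep the E geometry and beat oligomerisation.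

**20 ⇒ 19 ⇒ 17.** The C6–O acyl bond and the C7–C8 bond are cut (sulfonyl carbanion onto a nitrile). C7 arrives with its activating group in one operation. The nitrile must be the only electrophile present and C9 must not be deprotonated irreversibly.

**17 ⇒ 15 ⇒ 14 ⇒ 13 ⇒ 12.** The C5–C6 and C4–CH3 bonds are cut (syn carbometalation of an alkyne, then hydroxymethylation), then C3–C4 (alkynylation of a primary iodide), then the C3–O protecting group. The E-trisubstituted alkene is reduced to an alkyne, whose geometry problem is solved by syn addition. The organometallic steps must tolerate the nitrile.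

**12 ⇒ 11.** The C8–C9 bond is cut (one-carbon reductive homologation of a ketone). This returns the C9 carbonyl that the cycloaddition delivers. The forward step must end with C8 trans to the C2 chain, which base equilibration provides.

**11 ⇒ 5 + 8.** C1–C9 and C10–C11, both bonds of ring A that are not in the alkene, are cut. One step then makes the ring, the quaternary carbon and the C1/C11 relationship from an acyclic alkene of defined geometry. The forward step must be regioselective, suprafacial and face-selective. In 5 the primary oxygen carries a tert-butyldiphenylsilyl group in place of the more labile tert-butyldimethylsilyl group, so that it survives the triflate medium and the later aqueous acid and interferes least with the cation.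

**5 ⇒ 4 ⇒ 3 ⇒ 1 + 2, and 8 ⇒ 6 + 7.** The C1=C11 double bond (carbonyl olefination with a stabilised ylide) and the amide C–N bond are cut. All four starting materials are commercial. The only demand is E selectivity in the olefination.

## Other disconnections considered

**Alternative 1:** The cut is the C2'=C3' double bond of ring C.

- Forward step: the second-generation Grubbs catalyst, (H2IMes)(PCy3)Cl2Ru=CHPh, would join the two vinyl groups of a mixed peroxyketal with loss of ethylene and give the methoxy dioxene A1.
- In its favour: the ring enforces the cis alkene, the O–O bond and C4' arrive in a separately made fragment, and the conditions are neutral.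
- Against it as the organising step: it presupposes the complete bicyclic diene, so C1, C9, C11 and both carbocycles must be solved elsewhere. Both vinyl groups sit on fully substituted carbons, the strained E-cyclononene may be opened by the catalyst, and an enantioenriched tertiary hydroperoxide is required.
- Structure: it builds ring C and none of the contiguous stereocentres, whereas step 5 builds ring A with C1 and C11. The two are complementary.
- Mechanism: a metal-alkylidene cycloaddition/cycloreversion that transmits no stereochemical information beyond alkene geometry, against a polar cycloaddition that transmits alkene geometry into two stereocentres.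
- Step economy: one bond and one ring against two bonds, one ring and two stereocentres.
- Where it is equal or better: on convergence and late-stage functional-group tolerance it is the better of the two, and for ring C it is judged superior to any polar peroxide cyclisation. It is therefore kept as step 25, applied to 35.

**Alternative 2:** The cut is the C6–C7 bond of ring B.

- Forward step: Pd(PPh3)4 with dppe (zerovalent palladium) would ionise an allylic methyl carbonate of the type of 20, and the β-keto sulfone carbanion would attack the CH2 terminus to give the nine-membered keto sulfone A2.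
- In its favour: a medium ring closed under neutral conditions with a soft nucleophile, E geometry and trans fusion carried in from the open chain, and C7 introduced together with its activating group.
- Against it here: the entropic and strain penalty of a nine-membered ring, the competing seven-membered closure at the substituted terminus, possible loss of alkene geometry through the allyl complex, the extra step to remove the sulfone, and the fact that no lasting stereocentre is made.
- Structure: ring B against ring A.
- Mechanism: ionisation and outer-sphere attack, stereochemically silent at a CH2 terminus, against a stereospecific cycloaddition.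
- Step economy: one bond and one ring plus a desulfonylation, against two bonds and two stereocentres in one step.
- Where it is equal or better: for the nine-membered ring it is the better tool, since no cycloaddition offers that ring, and it is equal in mildness. It is used as step 13, but it needs a cyclobutane with C1, C9 and C11 already set and cannot carry the stereochemical strategy.

**Alternative 3:** The cut is the ring bond C10–C11, made by enlarging a cyclopropane.

- Forward step: Ti(OiPr)4, one antipode of diethyl tartrate and tert-butyl hydroperoxide would epoxidise the cyclopropylidene allylic alcohol A4; opening at the tertiary carbon and shift of a cyclopropane CH2 would give the cyclobutanone A3.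
- In its favour: catalytic, reagent-controlled asymmetric induction whose sense follows an established mnemonic, cheap ligands, a small precursor, and no triflic anhydride.
- Against it here: only C11 and one ring bond are made, and the carbonyl sits on C1 instead of C9. The C2–C3 chain must then be attached to the carbonyl carbon and C9 functionalised afterwards. The methyl/chain cis relationship has to be created in a separate diastereoselective step, probably needing hydroxyl direction, whereas step 5 reads it from alkene geometry.
- Structure: both give an enantioenriched cyclobutanone with C11 quaternary, but 11 already contains C1, C2, C3, C9, C10, C11 and both oxygens in place.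
- Mechanism: epoxidation followed by a 1,2-shift with inversion at the migration terminus, against a concerted asynchronous cycloaddition.
- Step economy: A3 is reached in fewer steps than 11, but several further bond-forming and stereocontrolling steps are needed to reach the stage of 12, so the chosen plan is expected to be shorter overall.
- Where it is equal or better: on predictability of the absolute configuration and on cost of the chiral source it is the better of the two; the chosen plan uses a stoichiometric auxiliary whose face selection rests on a steric model. Up to the cyclobutanone it is equal or better in step count.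

Key step: step 5

**Remarks and assumptions**

- Check of structures: alkene 5, amide 8 and ketone 11 were compared atom by atom with C1 and C11 of the target (methyl cis and C1' trans to the C2 chain; ring CH of 11 is R, quaternary carbon S) and are mutually consistent. The only change made is the silyl group.
- On the auxiliary: the enantiomer of the amide is chosen to deliver ketone 11, and nothing else depends on that choice.
- Assumption on C1': the peroxy-hemiketal epimerises through its open-chain hydroperoxy enone, and the configuration drawn is taken to be the preferred, isolable epimer. If both are populated, the unwanted one is re-equilibrated.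
- Safety choices: CH2Cl2 replaces 1,2-dichloroethane and CCl4 in step 5; activated DMSO replaces chromium oxidants; SmI2 replaces amalgams; no tin and no HMPA are used. H2O2 is used as a dilute, dried ethereal solution that is never concentrated, and 32–34 are kept in solution behind a shield. Me3Al and iBu2AlH are handled as commercial solutions under argon.

## Route

Step 1
Reactants: 1 3-(benzyloxy)propanal; 2 ethyl 2-(triphenylphosphoranylidene)propanoate
Product: 3 ethyl (E)-5-(benzyloxy)-2-methylpent-2-enoate
Conditions: CH2Cl2, 0 °C → rt
Reagents that add atoms: none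
Why: Wittig olefination with a stabilised α-methyl ylide; the reversible, product-like transition state should place the ester trans to the alkyl chain and give the E-trisubstituted enoate, and the neutral conditions spare the β-alkoxy aldehyde from elimination.

Step 2
Reactants: 3 ethyl (E)-5-(benzyloxy)-2-methylpent-2-enoate
Product: 4 (E)-5-(benzyloxy)-2-methylpent-2-en-1-ol
Conditions: iBu2AlH (2.2 equiv), toluene, −78 → 0 °C; aq. potassium sodium tartrate
Reagents that add atoms: none
Why: iBu2AlH reduces the conjugated ester by two 1,2-hydride transfers without touching the C=C bond or the benzyl ether, so the alkene geometry is not at risk.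

Step 3
Reactants: 4 (E)-5-(benzyloxy)-2-methylpent-2-en-1-ol
Product: 5 (E)-5-(benzyloxy)-2-methylpent-2-enyl tert-butyldiphenylsilyl ether
Conditions: TBDPSCl, imidazole, CH2Cl2, 0 °C → rt
Reagents that add atoms: tert-butyl(chloro)diphenylsilane, CC(C)(C)[Si](Cl)(c1ccccc1)c1ccccc1
Why: Imidazole-promoted silylation of the primary allylic alcohol; the tert-butyldiphenylsilyl group is chosen because it should survive the triflate salts of step 5 and the aqueous acid of step 11, and its bulky, weakly basic oxygen should interfere least with the cationic cycloaddition.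

Step 4
Reactants: 6 trans-2,5-dimethylpyrrolidine; 7 acetyl chloride
Product: 8 1-acetyl-trans-2,5-dimethylpyrrolidine
Conditions: Et3N, CH2Cl2, 0 °C → rt
Reagents that add atoms: none
Why: Schotten–Baumann-type N-acylation of the secondary amine; the two stereocentres are not involved.

Step 5
Reactants: 8 1-acetyl-trans-2,5-dimethylpyrrolidine (the enantiomer that gives 11); 5 (E)-5-(benzyloxy)-2-methylpent-2-enyl tert-butyldiphenylsilyl ether
Product: 11 (2R,3S)-2-[2-(benzyloxy)ethyl]-3-[(tert-butyldiphenylsilyloxy)methyl]-3-methylcyclobutan-1-one, via keteniminium triflate 9 (not isolated), via cyclobutaniminium triflate 10 (not isolated)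
Conditions: 8 (1.6 equiv), 2,6-di-tert-butylpyridine, Tf2O (1.5 equiv), CH2Cl2, −20 °C; 5, 40 °C; then aq. NaHCO3, rt
Reagents that add atoms: water, O (carbonyl oxygen of 11); triflic anhydride, O=S(=O)(OS(=O)(=O)C(F)(F)F)C(F)(F)F (triflate counter-ion of 9 and 10 only)
Why: O-Triflation of 8 and loss of triflic acid to the hindered pyridine give the linear keteniminium ion 9; its central carbon (future C9) is attacked by the less substituted alkene carbon of 5 (future C1), positive charge builds on the tertiary carbon (C11) and collapses onto the enamine-like CH2 terminus (C10) before rotation about C1–C11, and hydrolysis of 10 unveils the C9 ketone. The closest known reaction type is the keteniminium–alkene [2+2] cycloaddition of Tf2O-activated tertiary amides, including its auxiliary-controlled version with C2-symmetric pyrrolidines. Ring A is closed in an intermolecular, concerted but asynchronous [2+2] mode, suprafacial on the alkene and crossed on the keteniminium ion, with C1–C9 formed ahead of C10–C11. The relative configuration of C1 and C11 is controlled by the E geometry of 5: the methyl group and the chain that are cis on the alkene stay cis on the ring, and the silyloxymethyl carbon ends trans to the chain. The absolute configuration of both centres is controlled by the auxiliary: in the crossed approach over one face of the C=N bond the bulky C11 terminus should lie on the side where the neighbouring ring methyl points away, with the C1 hydrogen under the methyl that points toward the alkene, so the auxiliary must be of the sense that gives the (2R,3S) ketone. The step needs regioselectivity, retention of alkene geometry and face selection; these rest on the tertiary cation at C11, on the short lifetime of the dipolar species and on the auxiliary, and the bulky silyloxy group is meant to limit both inductive erosion of the regiochemical bias and interference by oxygen. Using 5 as the limiting component with an excess of 9 counters self-condensation of the unsubstituted keteniminium ion.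

Step 6
Reactants: 11 (2R,3S)-2-[2-(benzyloxy)ethyl]-3-[(tert-butyldiphenylsilyloxy)methyl]-3-methylcyclobutan-1-one
Product: 12 (1R,2S,3S)-2-[2-(benzyloxy)ethyl]-3-[(tert-butyldiphenylsilyloxy)methyl]-3-methylcyclobutane-1-carbonitrile
Conditions: TosMIC, t-BuOK, DME/EtOH, 0 °C → rt; then t-BuOK, t-BuOH/THF, rt
Reagents that add atoms: p-toluenesulfonylmethyl isocyanide (TosMIC), Cc1ccc(cc1)S(=O)(=O)C[N+]#[C-]
Why: Van Leusen reductive cyanation: the TosMIC anion adds to the strained ketone and the oxazoline intermediate fragments with loss of sulfinate and formate, leaving C9 as a nitrile-bearing CH. C9 is set under thermodynamic control, because base equilibrates the α-cyano carbanion and the nitrile should settle trans to the C2 chain on C1. Any enolisation of 11 toward C1 beforehand is harmless, as the chain already lies trans to the larger silyloxymethyl group.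

Step 7
Reactants: 12 (1R,2S,3S)-2-[2-(benzyloxy)ethyl]-3-[(tert-butyldiphenylsilyloxy)methyl]-3-methylcyclobutane-1-carbonitrile
Product: 13 (1R,2S,3S)-3-[(tert-butyldiphenylsilyloxy)methyl]-2-(2-hydroxyethyl)-3-methylcyclobutane-1-carbonitrile
Conditions: H2 (1 atm), Pd/C, EtOAc, rt
Reagents that add atoms: none
Why: Hydrogenolysis of the benzyl ether on palladium; at atmospheric pressure in ethyl acetate the aliphatic nitrile and the silyl ether should be left alone, and no alkene is present at this stage.

Step 8
Reactants: 13 (1R,2S,3S)-3-[(tert-butyldiphenylsilyloxy)methyl]-2-(2-hydroxyethyl)-3-methylcyclobutane-1-carbonitrile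
Product: 14 (1R,2S,3S)-3-[(tert-butyldiphenylsilyloxy)methyl]-2-(2-iodoethyl)-3-methylcyclobutane-1-carbonitrile
Conditions: I2, PPh3, imidazole, CH2Cl2, 0 °C → rt
Reagents that add atoms: iodine, [I][I]
Why: Appel-type iodination (phosphonium activation of the primary alcohol, then SN2 by iodide); the neutral conditions keep the nitrile and its α-stereocentre intact.

Step 9
Reactants: 14 (1R,2S,3S)-3-[(tert-butyldiphenylsilyloxy)methyl]-2-(2-iodoethyl)-3-methylcyclobutane-1-carbonitrile
Product: 15 (1R,2S,3S)-2-(but-3-yn-1-yl)-3-[(tert-butyldiphenylsilyloxy)methyl]-3-methylcyclobutane-1-carbonitrile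
Conditions: LiC≡CH·H2NCH2CH2NH2, DMSO, 15 °C → rt
Reagents that add atoms: lithium acetylide–ethylenediamine complex, [Li+].[C-]#C.NCCN
Why: SN2 alkylation of the acetylide at the unhindered primary iodide in a dipolar aprotic solvent; the acetylide is too weak a base to deprotonate the nitrile irreversibly, and any epimerisation at C9 would return the trans isomer.

Step 10
Reactants: 15 (1R,2S,3S)-2-(but-3-yn-1-yl)-3-[(tert-butyldiphenylsilyloxy)methyl]-3-methylcyclobutane-1-carbonitrile
Product: 17 (1R,2S,3S)-3-[(tert-butyldiphenylsilyloxy)methyl]-2-[(E)-5-hydroxy-3-methylpent-3-en-1-yl]-3-methylcyclobutane-1-carbonitrile, via alkenylalane 16 (not isolated)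
Conditions: Me3Al (4 equiv), Cp2ZrCl2 (25 mol %), CH2Cl2, 0 °C → rt; then (CH2O)n, 0 °C → rt
Reagents that add atoms: trimethylaluminium, C[Al](C)C; formaldehyde (as paraformaldehyde), C=O
Why: Zirconium-catalysed methylalumination (Negishi carboalumination) adds CH3 and Al syn across the terminal alkyne with the methyl on the internal carbon, and the alkenylalane 16 is trapped by formaldehyde with retention, so C3 and the CH2OH carbon C6 end trans (E). One equivalent of Me3Al is expected to be held as the Lewis adduct of the nitrile, which does not accept a methyl group at room temperature; hence the excess.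

Step 11
Reactants: 17 (1R,2S,3S)-3-[(tert-butyldiphenylsilyloxy)methyl]-2-[(E)-5-hydroxy-3-methylpent-3-en-1-yl]-3-methylcyclobutane-1-carbonitrile
Product: 19 1-{(1R,2S,3S)-3-[(tert-butyldiphenylsilyloxy)methyl]-2-[(E)-5-hydroxy-3-methylpent-3-en-1-yl]-3-methylcyclobutyl}-2-(phenylsulfonyl)ethan-1-one, via enamino sulfone 18 (not isolated)
Conditions: PhSO2CH3 (3.2 equiv), n-BuLi, THF, −78 °C; 17, −78 → 0 °C; then 1 M HCl, THF, rt
Reagents that add atoms: methyl phenyl sulfone, CS(=O)(=O)c1ccccc1; water, O
Why: Thorpe-type addition of the α-sulfonyl carbanion to the nitrile gives the metallated β-enamino sulfone 18, which resists further attack and is hydrolysed by aqueous acid to the β-keto sulfone; one equivalent of carbanion is consumed by the hydroxyl group and one by the acidic adduct. C9 keeps its configuration because the acidic site of the product is C7.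

Step 12
Reactants: 19 1-{(1R,2S,3S)-3-[(tert-butyldiphenylsilyloxy)methyl]-2-[(E)-5-hydroxy-3-methylpent-3-en-1-yl]-3-methylcyclobutyl}-2-(phenylsulfonyl)ethan-1-one
Product: 20 1-{(1R,2S,3S)-3-[(tert-butyldiphenylsilyloxy)methyl]-2-[(E)-5-(methoxycarbonyloxy)-3-methylpent-3-en-1-yl]-3-methylcyclobutyl}-2-(phenylsulfonyl)ethan-1-one
Conditions: ClCO2Me, pyridine, CH2Cl2, 0 °C
Reagents that add atoms: methyl chloroformate, COC(=O)Cl
Why: Acylation of the primary allylic alcohol; pyridine is too weak a base to enolise the β-keto sulfone, so acylation at C7 or at the enol oxygen is not expected.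

Step 13
Reactants: 20 1-{(1R,2S,3S)-3-[(tert-butyldiphenylsilyloxy)methyl]-2-[(E)-5-(methoxycarbonyloxy)-3-methylpent-3-en-1-yl]-3-methylcyclobutyl}-2-(phenylsulfonyl)ethan-1-one
Product: 21 (1S,4E,9R,11S)-11-[(tert-butyldiphenylsilyloxy)methyl]-4,11-dimethyl-7-(phenylsulfonyl)bicyclo[7.2.0]undec-4-en-8-one (C7 epimers)
Conditions: Pd(PPh3)4 (10 mol %), dppe (12 mol %), THF, reflux, slow addition (2 mM)
Reagents that add atoms: none
Why: Intramolecular Tsuji–Trost allylic alkylation: zerovalent palladium ionises the allylic carbonate, the methoxide released on decarboxylation deprotonates C7, and the soft carbanion attacks the unsubstituted terminus C6 of the allyl unit, closing the nine-membered ring in preference to the seven-membered ring that attack at the fully substituted terminus C4 would give. The E geometry is carried over from the syn allyl complex and the trans ring fusion from 20; the configuration at C7 is of no consequence.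

Step 14
Reactants: 21 (1S,4E,9R,11S)-11-[(tert-butyldiphenylsilyloxy)methyl]-4,11-dimethyl-7-(phenylsulfonyl)bicyclo[7.2.0]undec-4-en-8-one
Product: 22 (1S,4E,9R,11S)-11-[(tert-butyldiphenylsilyloxy)methyl]-4,11-dimethylbicyclo[7.2.0]undec-4-en-8-one
Conditions: SmI2 (2.5 equiv), THF/MeOH, −78 °C
Reagents that add atoms: none
Why: Single-electron reduction of the β-keto sulfone by SmI2 (divalent samarium) expels benzenesulfinate and leaves a samarium enolate that methanol protonates at C7; the isolated alkene, the silyl ether and C9 are not affected.

Step 15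
Reactants: 22 (1S,4E,9R,11S)-11-[(tert-butyldiphenylsilyloxy)methyl]-4,11-dimethylbicyclo[7.2.0]undec-4-en-8-one
Product: 23 tert-butyl{[(1S,4E,9R,11S)-4,11-dimethyl-8-methylidenebicyclo[7.2.0]undec-4-en-11-yl]methoxy}diphenylsilane
Conditions: Ph3PCH3Br, t-BuOK, toluene, rt → 60 °C
Reagents that add atoms: methyltriphenylphosphonium bromide, C[P+](c1ccccc1)(c1ccccc1)c1ccccc1.[Br-]
Why: Wittig methylenation of the ring ketone with the non-stabilised ylide; enolisation toward C9 would be harmless because the trans-fused ketone is the thermodynamically preferred epimer.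

Step 16
Reactants: 23 tert-butyl{[(1S,4E,9R,11S)-4,11-dimethyl-8-methylidenebicyclo[7.2.0]undec-4-en-11-yl]methoxy}diphenylsilane
Product: 24 [(1S,4E,9R,11S)-4,11-dimethyl-8-methylidenebicyclo[7.2.0]undec-4-en-11-yl]methanol
Conditions: TBAF, THF, rt → 45 °C
Reagents that add atoms: none
Why: Fluoride cleaves the Si–O bond, driven by the strong Si–F bond; the neopentyl position slows the reaction, hence gentle warming, and the diene is inert to fluoride.

Step 17
Reactants: 24 [(1S,4E,9R,11S)-4,11-dimethyl-8-methylidenebicyclo[7.2.0]undec-4-en-11-yl]methanol
Product: 25 (1S,4E,9R,11S)-4,11-dimethyl-8-methylidenebicyclo[7.2.0]undec-4-ene-11-carbaldehyde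
Conditions: SO3·pyridine, DMSO, iPr2NEt, CH2Cl2, 0 °C
Reagents that add atoms: none
Why: Parikh–Doering oxidation (activated DMSO) stops at the aldehyde under weakly basic conditions that do not endanger the strained E-alkene; the aldehyde has no α-hydrogen and cannot epimerise.

Step 18
Reactants: 25 (1S,4E,9R,11S)-4,11-dimethyl-8-methylidenebicyclo[7.2.0]undec-4-ene-11-carbaldehyde
Product: 26 1-[(1S,4E,9R,11S)-4,11-dimethyl-8-methylidenebicyclo[7.2.0]undec-4-en-11-yl]prop-2-yn-1-ol (both carbinol epimers)
Conditions: HC≡CMgBr, THF, −20 → 0 °C
Reagents that add atoms: ethynylmagnesium bromide, C#C[Mg]Br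
Why: 1,2-Addition of the alkynyl Grignard reagent to the non-enolisable neopentyl aldehyde; both carbinol epimers are acceptable because this carbon becomes sp2 in step 20.

Step 19
Reactants: 26 1-[(1S,4E,9R,11S)-4,11-dimethyl-8-methylidenebicyclo[7.2.0]undec-4-en-11-yl]prop-2-yn-1-ol
Product: 27 (1S,4E,9R,11S)-11-(1-methoxyprop-2-yn-1-yl)-4,11-dimethyl-8-methylidenebicyclo[7.2.0]undec-4-ene (both epimers)
Conditions: NaH (1.1 equiv), MeI, THF, 0 °C → rt
Reagents that add atoms: iodomethane, CI
Why: Williamson etherification of the sodium alkoxide; with one equivalent of NaH in THF the terminal alkyne is not deprotonated to a significant extent, so C-methylation is not expected.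

Step 20
Reactants: 27 (1S,4E,9R,11S)-11-(1-methoxyprop-2-yn-1-yl)-4,11-dimethyl-8-methylidenebicyclo[7.2.0]undec-4-ene
Product: 28 (1S,4E,9R,11S)-11-(1-methoxypropa-1,2-dien-1-yl)-4,11-dimethyl-8-methylidenebicyclo[7.2.0]undec-4-ene
Conditions: t-BuOK (0.3 equiv), THF/DMSO, 0 °C → rt
Reagents that add atoms: none
Why: Base-catalysed propargyl-to-allenyl ether isomerisation (1,3-prototropic shift through the propargyl/allenyl anion), driven by conjugation of the oxygen lone pair with the cumulene; the quaternary C11 blocks any further migration.

Step 21
Reactants: 29 (S)-2-methylglycidol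
Product: 31 (S)-2-methyl-2-vinyloxirane, via epoxy aldehyde 30 (not isolated)
Conditions: SO3·pyridine, iPr2NEt, DMSO, 15 °C; then Ph3PCH3Br, t-BuOK (excess), DMSO, rt; distillation
Reagents that add atoms: methyltriphenylphosphonium bromide, C[P+](c1ccccc1)(c1ccccc1)c1ccccc1.[Br-]
Why: Parikh–Doering oxidation to the non-enolisable epoxy aldehyde 30, followed in the same pot by Wittig methylenation, turns CH2OH into vinyl without touching the quaternary stereocentre. The volatile product is taken out of the high-boiling medium by distillation.

Step 22
Reactants: 31 (S)-2-methyl-2-vinyloxirane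
Product: 32 (R)-2-hydroperoxy-2-methylbut-3-en-1-ol
Conditions: H2O2 (dried ethereal solution, 4 equiv), H3PMo12O40 (1 mol %), Et2O, 0 °C → rt
Reagents that add atoms: hydrogen peroxide, OO
Why: Heteropolyacid-catalysed perhydrolysis of the epoxide: H2O2 opens the activated oxirane at the more substituted, allylic carbon from the side opposite the C–O bond (borderline SN2), so the tertiary centre is inverted and the (S)-epoxide should give the (R)-hydroperoxide, which sets C4'. Excess H2O2 suppresses dialkyl peroxide formation.

Step 23
Reactants: 32 (R)-2-hydroperoxy-2-methylbut-3-en-1-ol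
Product: 34 (R)-1-(tert-butyldimethylsilyloxy)-2-methylbut-3-en-2-yl hydroperoxide, via bis-silyl peroxide 33 (not isolated)
Conditions: TBSCl (2.5 equiv), imidazole, DMF, 0 °C → rt; then K2CO3, MeOH, 0 °C
Reagents that add atoms: tert-butyl(chloro)dimethylsilane, CC(C)(C)[Si](C)(C)Cl
Why: Both OH and OOH are silylated; the Si–OO bond is then cleaved selectively by carbonate-catalysed methanolysis, because the hydroperoxide anion is a far better leaving group than an alkoxide (as with silyl esters and aryl silyl ethers). The stereocentre is not involved.

Step 24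
Reactants: 28 (1S,4E,9R,11S)-11-(1-methoxypropa-1,2-dien-1-yl)-4,11-dimethyl-8-methylidenebicyclo[7.2.0]undec-4-ene; 34 (R)-1-(tert-butyldimethylsilyloxy)-2-methylbut-3-en-2-yl hydroperoxide
Product: 35 tert-butyl{[(2R)-2-({1-[(1S,4E,9R,11S)-4,11-dimethyl-8-methylidenebicyclo[7.2.0]undec-4-en-11-yl]-1-methoxyprop-2-en-1-yl}peroxy)-2-methylbut-3-en-1-yl]oxy}dimethylsilane (both C1' epimers)
Conditions: PPTS (10 mol %), 4 Å MS, CH2Cl2, −20 → 0 °C
Reagents that add atoms: none
Why: Proposed new method: PPTS protonates the central carbon of the methoxyallene to a 1-methoxyallyl (oxocarbenium) cation and the O–H of 34 adds at the oxygen-bearing carbon C1', the site of highest positive charge, giving the vinyl-substituted mixed peroxyketal without passing through an enone; the closest known reaction types are the acid- or palladium-catalysed addition of alcohols to alkoxyallenes (mixed acrolein acetals) and the acid-catalysed addition of hydroperoxides to enol ethers such as 2-methoxypropene. C1' forms as both epimers, which converge in step 26, and C4' is not touched.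

Step 25
Reactants: 35 tert-butyl{[(2R)-2-({1-[(1S,4E,9R,11S)-4,11-dimethyl-8-methylidenebicyclo[7.2.0]undec-4-en-11-yl]-1-methoxyprop-2-en-1-yl}peroxy)-2-methylbut-3-en-1-yl]oxy}dimethylsilane
Product: 36 tert-butyl({(6R)-3-[(1S,4E,9R,11S)-4,11-dimethyl-8-methylidenebicyclo[7.2.0]undec-4-en-11-yl]-3-methoxy-6-methyl-3,6-dihydro-1,2-dioxin-6-yl}methoxy)dimethylsilane (both C3 epimers)
Conditions: (H2IMes)(PCy3)Cl2Ru=CHPh (10 mol %), CH2Cl2 (2 mM), 40 °C, Ar sparge
Reagents that add atoms: none
Why: Ring-closing olefin metathesis through ruthenium alkylidene and metallacyclobutane intermediates joins the two monosubstituted vinyl groups, the only alkenes that can initiate readily, and the six-membered ring enforces the cis C2'=C3' bond; dialkyl peroxides without α-hydrogen are tolerated by the catalyst. High dilution and removal of ethylene disfavour opening of the strained ring alkene, and the 1,1-disubstituted C8 methylene is too hindered to compete.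

Step 26
Reactants: 36 tert-butyl({(6R)-3-[(1S,4E,9R,11S)-4,11-dimethyl-8-methylidenebicyclo[7.2.0]undec-4-en-11-yl]-3-methoxy-6-methyl-3,6-dihydro-1,2-dioxin-6-yl}methoxy)dimethylsilane
Product: 38 (3R,6R)-3-[(1S,4E,9R,11S)-4,11-dimethyl-8-methylidenebicyclo[7.2.0]undec-4-en-11-yl]-6-(hydroxymethyl)-6-methyl-3,6-dihydro-1,2-dioxin-3-ol, via hydroxy methyl ketal 37 (not isolated)
Conditions: TBAF, THF, 0 °C → rt; then PPTS, THF/H2O, rt
Reagents that add atoms: water, O
Why: Fluoride removes the primary silyl group; mild aqueous acid then ionises the methyl peroxyketal and water gives the peroxy-hemiketal, which equilibrates through its open-chain (Z)-hydroperoxy enone so that C1' should settle in the preferred configuration (hydroxyl pseudo-axial by the anomeric effect, the bulky C11 substituent pseudo-equatorial). The acid is kept weak because of the strained E-alkene, and the epoxide is not yet present.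

Step 27
Reactants: 38 (3R,6R)-3-[(1S,4E,9R,11S)-4,11-dimethyl-8-methylidenebicyclo[7.2.0]undec-4-en-11-yl]-6-(hydroxymethyl)-6-methyl-3,6-dihydro-1,2-dioxin-3-ol
Product: 39 (3R,6R)-3-[(1S,4S,5S,9R,11S)-4,5-epoxy-4,11-dimethyl-8-methylidenebicyclo[7.2.0]undecan-11-yl]-6-(hydroxymethyl)-6-methyl-3,6-dihydro-1,2-dioxin-3-ol (target)
Conditions: mCPBA (1.05 equiv), NaHCO3, CH2Cl2, −20 → 0 °C
Reagents that add atoms: 3-chloroperoxybenzoic acid (mCPBA), O=C(OO)c1cccc(Cl)c1
Why: Prilezhaev epoxidation: the strained, electron-rich trisubstituted E-alkene should react far faster than the 1,1-disubstituted methylene or the dioxene alkene, which is deactivated by two allylic oxygens, and the concerted syn transfer keeps C3 and C6 trans on the oxirane. The peracid should attack the exposed outer face of the preferred conformers of the E-cyclononene, the same facial preference that leads from caryophyllene to its 4,5-oxide, which in this enantiomeric series means the (4S,5S) epoxide; bicarbonate protects the acid-labile product.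

## Compound list

1 | 3-(benzyloxy)propanal | O=CCCOCc1ccccc1 | starting material
2 | ethyl 2-(triphenylphosphoranylidene)propanoate | CCOC(=O)C(C)=P(c1ccccc1)(c1ccccc1)c1ccccc1 | starting material
3 | ethyl (E)-5-(benzyloxy)-2-methylpent-2-enoate | CCOC(=O)/C(C)=C/CCOCc1ccccc1 | intermediate
4 | (E)-5-(benzyloxy)-2-methylpent-2-en-1-ol | OC/C(C)=C/CCOCc1ccccc1 | intermediate
5 | (E)-5-(benzyloxy)-2-methylpent-2-enyl tert-butyldiphenylsilyl ether | C/C(CO[Si](c1ccccc1)(c1ccccc1)C(C)(C)C)=C\CCOCc1ccccc1 | intermediate
6 | trans-2,5-dimethylpyrrolidine (one enantiomer; the auxiliary is drawn without stereodescriptors here and in 8–10) | CC1CCC(C)N1 | starting material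
7 | acetyl chloride | CC(=O)Cl | starting material
8 | 1-acetyl-trans-2,5-dimethylpyrrolidine | CC(=O)N1C(C)CCC1C | intermediate
9 | 1-ethenylidene-trans-2,5-dimethylpyrrolidinium triflate | C=C=[N+]1C(C)CCC1C.[O-]S(=O)(=O)C(F)(F)F | intermediate
10 | 1-{(2R,3S)-2-[2-(benzyloxy)ethyl]-3-[(tert-butyldiphenylsilyloxy)methyl]-3-methylcyclobutylidene}-trans-2,5-dimethylpyrrolidinium triflate | CC1CCC(C)[N+]1=C1C[C@](C)(CO[Si](c2ccccc2)(c2ccccc2)C(C)(C)C)[C@H]1CCOCc1ccccc1.[O-]S(=O)(=O)C(F)(F)F | intermediate
11 | (2R,3S)-2-[2-(benzyloxy)ethyl]-3-[(tert-butyldiphenylsilyloxy)methyl]-3-methylcyclobutan-1-one | O=C1C[C@](C)(CO[Si](c2ccccc2)(c2ccccc2)C(C)(C)C)[C@H]1CCOCc1ccccc1 | intermediate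
12 | (1R,2S,3S)-2-[2-(benzyloxy)ethyl]-3-[(tert-butyldiphenylsilyloxy)methyl]-3-methylcyclobutane-1-carbonitrile | N#C[C@@H]1C[C@](C)(CO[Si](c2ccccc2)(c2ccccc2)C(C)(C)C)[C@H]1CCOCc1ccccc1 | intermediate
13 | (1R,2S,3S)-3-[(tert-butyldiphenylsilyloxy)methyl]-2-(2-hydroxyethyl)-3-methylcyclobutane-1-carbonitrile | N#C[C@@H]1C[C@](C)(CO[Si](c2ccccc2)(c2ccccc2)C(C)(C)C)[C@H]1CCO | intermediate
14 | (1R,2S,3S)-3-[(tert-butyldiphenylsilyloxy)methyl]-2-(2-iodoethyl)-3-methylcyclobutane-1-carbonitrile | N#C[C@@H]1C[C@](C)(CO[Si](c2ccccc2)(c2ccccc2)C(C)(C)C)[C@H]1CCI | intermediate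
15 | (1R,2S,3S)-2-(but-3-yn-1-yl)-3-[(tert-butyldiphenylsilyloxy)methyl]-3-methylcyclobutane-1-carbonitrile | N#C[C@@H]1C[C@](C)(CO[Si](c2ccccc2)(c2ccccc2)C(C)(C)C)[C@H]1CCC#C | intermediate
16 | (1R,2S,3S)-3-[(tert-butyldiphenylsilyloxy)methyl]-2-[(E)-4-(dimethylalumanyl)-3-methylbut-3-en-1-yl]-3-methylcyclobutane-1-carbonitrile | N#C[C@@H]1C[C@](C)(CO[Si](c2ccccc2)(c2ccccc2)C(C)(C)C)[C@H]1CC/C(C)=C/[Al](C)C | intermediate
17 | (1R,2S,3S)-3-[(tert-butyldiphenylsilyloxy)methyl]-2-[(E)-5-hydroxy-3-methylpent-3-en-1-yl]-3-methylcyclobutane-1-carbonitrile | N#C[C@@H]1C[C@](C)(CO[Si](c2ccccc2)(c2ccccc2)C(C)(C)C)[C@H]1CC/C(C)=C/CO | intermediate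
18 | 1-{(1R,2S,3S)-3-[(tert-butyldiphenylsilyloxy)methyl]-2-[(E)-5-hydroxy-3-methylpent-3-en-1-yl]-3-methylcyclobutyl}-2-(phenylsulfonyl)ethen-1-amine (enamine geometry not defined) | NC(=CS(=O)(=O)c1ccccc1)[C@@H]1C[C@](C)(CO[Si](c2ccccc2)(c2ccccc2)C(C)(C)C)[C@H]1CC/C(C)=C/CO | intermediate
19 | 1-{(1R,2S,3S)-3-[(tert-butyldiphenylsilyloxy)methyl]-2-[(E)-5-hydroxy-3-methylpent-3-en-1-yl]-3-methylcyclobutyl}-2-(phenylsulfonyl)ethan-1-one | O=C(CS(=O)(=O)c1ccccc1)[C@@H]1C[C@](C)(CO[Si](c2ccccc2)(c2ccccc2)C(C)(C)C)[C@H]1CC/C(C)=C/CO | intermediate
20 | 1-{(1R,2S,3S)-3-[(tert-butyldiphenylsilyloxy)methyl]-2-[(E)-5-(methoxycarbonyloxy)-3-methylpent-3-en-1-yl]-3-methylcyclobutyl}-2-(phenylsulfonyl)ethan-1-one | O=C(CS(=O)(=O)c1ccccc1)[C@@H]1C[C@](C)(CO[Si](c2ccccc2)(c2ccccc2)C(C)(C)C)[C@H]1CC/C(C)=C/COC(=O)OC | intermediate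
21 | (1S,4E,9R,11S)-11-[(tert-butyldiphenylsilyloxy)methyl]-4,11-dimethyl-7-(phenylsulfonyl)bicyclo[7.2.0]undec-4-en-8-one (C7 epimers) | O=C1C(S(=O)(=O)c2ccccc2)C/C=C(\C)CC[C@H]2[C@H]1C[C@]2(C)CO[Si](c1ccccc1)(c1ccccc1)C(C)(C)C | intermediate
22 | (1S,4E,9R,11S)-11-[(tert-butyldiphenylsilyloxy)methyl]-4,11-dimethylbicyclo[7.2.0]undec-4-en-8-one | O=C1CC/C=C(\C)CC[C@H]2[C@H]1C[C@]2(C)CO[Si](c1ccccc1)(c1ccccc1)C(C)(C)C | intermediate
23 | tert-butyl{[(1S,4E,9R,11S)-4,11-dimethyl-8-methylidenebicyclo[7.2.0]undec-4-en-11-yl]methoxy}diphenylsilane | C=C1CC/C=C(\C)CC[C@H]2[C@H]1C[C@]2(C)CO[Si](c1ccccc1)(c1ccccc1)C(C)(C)C | intermediate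
24 | [(1S,4E,9R,11S)-4,11-dimethyl-8-methylidenebicyclo[7.2.0]undec-4-en-11-yl]methanol | C=C1CC/C=C(\C)CC[C@H]2[C@H]1C[C@]2(C)CO | intermediate
25 | (1S,4E,9R,11S)-4,11-dimethyl-8-methylidenebicyclo[7.2.0]undec-4-ene-11-carbaldehyde | C=C1CC/C=C(\C)CC[C@H]2[C@H]1C[C@]2(C)C=O | intermediate
26 | 1-[(1S,4E,9R,11S)-4,11-dimethyl-8-methylidenebicyclo[7.2.0]undec-4-en-11-yl]prop-2-yn-1-ol (both carbinol epimers) | C=C1CC/C=C(\C)CC[C@H]2[C@H]1C[C@]2(C)C(O)C#C | intermediate
27 | (1S,4E,9R,11S)-11-(1-methoxyprop-2-yn-1-yl)-4,11-dimethyl-8-methylidenebicyclo[7.2.0]undec-4-ene (both epimers) | C=C1CC/C=C(\C)CC[C@H]2[C@H]1C[C@]2(C)C(OC)C#C | intermediate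
28 | (1S,4E,9R,11S)-11-(1-methoxypropa-1,2-dien-1-yl)-4,11-dimethyl-8-methylidenebicyclo[7.2.0]undec-4-ene | C=C1CC/C=C(\C)CC[C@H]2[C@H]1C[C@]2(C)C(OC)=C=C | intermediate
29 | (S)-2-methylglycidol, (2S)-(2-methyloxiran-2-yl)methanol | OC[C@@]1(C)CO1 | starting material
30 | (R)-2-methyloxirane-2-carbaldehyde | O=C[C@@]1(C)CO1 | intermediate
31 | (S)-2-methyl-2-vinyloxirane | C=C[C@@]1(C)CO1 | intermediate
32 | (R)-2-hydroperoxy-2-methylbut-3-en-1-ol | C=C[C@](C)(CO)OO | intermediate
33 | tert-butyl{[(2R)-2-(tert-butyldimethylsilylperoxy)-2-methylbut-3-en-1-yl]oxy}dimethylsilane | C=C[C@](C)(CO[Si](C)(C)C(C)(C)C)OO[Si](C)(C)C(C)(C)C | intermediate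
34 | (R)-1-(tert-butyldimethylsilyloxy)-2-methylbut-3-en-2-yl hydroperoxide | C=C[C@](C)(CO[Si](C)(C)C(C)(C)C)OO | intermediate
35 | tert-butyl{[(2R)-2-({1-[(1S,4E,9R,11S)-4,11-dimethyl-8-methylidenebicyclo[7.2.0]undec-4-en-11-yl]-1-methoxyprop-2-en-1-yl}peroxy)-2-methylbut-3-en-1-yl]oxy}dimethylsilane (both C1' epimers) | C=C1CC/C=C(\C)CC[C@H]2[C@H]1C[C@]2(C)C(OC)(C=C)OO[C@](C)(C=C)CO[Si](C)(C)C(C)(C)C | intermediate
36 | tert-butyl({(6R)-3-[(1S,4E,9R,11S)-4,11-dimethyl-8-methylidenebicyclo[7.2.0]undec-4-en-11-yl]-3-methoxy-6-methyl-3,6-dihydro-1,2-dioxin-6-yl}methoxy)dimethylsilane (both C3 epimers) | C=C1CC/C=C(\C)CC[C@H]2[C@H]1C[C@]2(C)C1(OC)C=C[C@](C)(CO[Si](C)(C)C(C)(C)C)OO1 | intermediate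
37 | {(6R)-3-[(1S,4E,9R,11S)-4,11-dimethyl-8-methylidenebicyclo[7.2.0]undec-4-en-11-yl]-3-methoxy-6-methyl-3,6-dihydro-1,2-dioxin-6-yl}methanol (both C3 epimers) | C=C1CC/C=C(\C)CC[C@H]2[C@H]1C[C@]2(C)C1(OC)C=C[C@](C)(CO)OO1 | intermediate
38 | (3R,6R)-3-[(1S,4E,9R,11S)-4,11-dimethyl-8-methylidenebicyclo[7.2.0]undec-4-en-11-yl]-6-(hydroxymethyl)-6-methyl-3,6-dihydro-1,2-dioxin-3-ol | C=C1CC/C=C(\C)CC[C@H]2[C@H]1C[C@]2(C)[C@@]1(O)C=C[C@](C)(CO)OO1 | intermediate
39 | (3R,6R)-3-[(1S,4S,5S,9R,11S)-4,5-epoxy-4,11-dimethyl-8-methylidenebicyclo[7.2.0]undecan-11-yl]-6-(hydroxymethyl)-6-methyl-3,6-dihydro-1,2-dioxin-3-ol | C=C1CC[C@@H]2O[C@@]2(C)CC[C@H]2[C@H]1C[C@]2(C)[C@@]1(O)C=C[C@](C)(CO)OO1 | target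

## Step count and least certain steps

Total step count: 27.
Longest linear sequence: 23 steps (steps 1–3, 5–20 and 24–27). Step 4 (auxiliary amide) and steps 21–23 (hydroperoxide fragment) are side branches.

**Step 24 (Proposed new method).** The most likely failure is attack of the hydroperoxide at the terminal carbon of the methoxyallyl cation, or hydration of the allene followed by conjugate addition, because C1' is flanked by the quaternary C11 and the unhindered CH2 end competes. The fallback uses known chemistry and separates the two events. It sets out from 28: PPTS-catalysed addition of methanol (alcohol addition to an alkoxyallene) gives the dimethyl ketal (1S,4E,9R,11S)-11-(1,1-dimethoxyprop-2-en-1-yl)-4,11-dimethyl-8-methylidenebicyclo[7.2.0]undec-4-ene F1. F1 is then submitted to acid-catalysed exchange of one methoxy group against 34 (peroxy-transketalisation, camphorsulfonic acid, 4 Å molecular sieves to take up methanol, CH2Cl2, 0 °C), under thermodynamic control at the ketal carbon, and comes back to the route at 35.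

**Step 5 (key step).** Three things may go wrong:
- the trisubstituted, inductively deactivated alkene may react too slowly, so that self-condensation of the unsubstituted keteniminium ion through its ynamine wins;
- face selection by an auxiliary that is two atoms away from the forming bonds may be poor;
- regiochemistry may leak, or the C11 cation may be captured by the benzyloxy oxygen if the dipolar species lives too long.

The fallback replaces the auxiliary-controlled ketene equivalent by a catalyst-controlled one. It sets out from 5: an enantioselective Lewis-acid-catalysed [2+2] cycloaddition with 2,2,2-trifluoroethyl buta-2,3-dienoate (chiral oxazaborolidine activated by AlBr3, CH2Cl2, −78 °C) has the same regiochemistry (allene central carbon to C1, CH2 to C11). It gives the alkylidenecyclobutane 2,2,2-trifluoroethyl 2-{2-[2-(benzyloxy)ethyl]-3-[(tert-butyldiphenylsilyloxy)methyl]-3-methylcyclobutylidene}acetate F2 (ring stereocentres as in 11). Ozonolysis of the exocyclic alkene (O3, CH2Cl2, −78 °C; then Me2S) comes back at 11.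

**Step 13.** The failures to expect are oligomerisation at practical concentrations, attack at the substituted allyl terminus (seven-membered ring), and loss of the E geometry by syn/anti interconversion of the allyl complex, since the Z nine-membered ring is the less strained. The fallback avoids an allyl-metal species altogether. It sets out from 19: the allylic alcohol is converted into the allylic chloride 1-{(1R,2S,3S)-3-[(tert-butyldiphenylsilyloxy)methyl]-2-[(E)-5-chloro-3-methylpent-3-en-1-yl]-3-methylcyclobutyl}-2-(phenylsulfonyl)ethan-1-one F3 (methanesulfonyl chloride, LiCl, 2,4,6-collidine, DMF, 0 °C). F3 is cyclised by direct SN2 alkylation of the keto sulfone carbanion at the primary carbon (Cs2CO3, MeCN, high dilution, 60 °C) and comes back at 21.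

**Step 22.** The tertiary allylic carbon may ionise instead of being displaced, which would erode the configuration at C4' or divert the opening to the terminal vinyl carbon. The fallback gives up reagent control at this centre and uses the enantiopure core as resolving element. It sets out from 32 of lowered enantiomeric purity, which is carried through steps 23–26; the contaminant is (S)-1-(tert-butyldimethylsilyloxy)-2-methylbut-3-en-2-yl hydroperoxide F4. Because C1' equilibrates at the hemiketal stage, only two diastereomers remain there, and the unwanted (6S) epimer of 38, F5, is removed by chromatography or crystallisation, so that the route is rejoined at 38.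

**Step 25.** Initiation at vinyl groups on two fully substituted carbons may be slow, and the catalyst may instead open the strained E-cyclononene or be consumed by redox reaction with the O–O bond. The fallback removes the strained alkene before metathesis by advancing the epoxidation that the target needs anyway. It sets out from 35:
- mCPBA/NaHCO3 gives the 4,5-epoxide of 35, F6;
- ring-closing metathesis under the conditions of step 25 gives the 4,5-epoxide of 36, F7;
- TBAF gives the 4,5-epoxide of 37, F8;
- the methyl ketal is hydrolysed under the mildest conditions that work (PPTS, wet acetone, 0 °C), and the route is rejoined at 39.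

The price is exposure of the epoxide to weak acid in the last operation.

Further compounds

F1 | step 24 | (1S,4E,9R,11S)-11-(1,1-dimethoxyprop-2-en-1-yl)-4,11-dimethyl-8-methylidenebicyclo[7.2.0]undec-4-ene | C=C1CC/C=C(\C)CC[C@H]2[C@H]1C[C@]2(C)C(OC)(OC)C=C
F2 | step 5 | 2,2,2-trifluoroethyl 2-{2-[2-(benzyloxy)ethyl]-3-[(tert-butyldiphenylsilyloxy)methyl]-3-methylcyclobutylidene}acetate (ring stereocentres as in 11, exocyclic alkene geometry not defined) | O=C(OCC(F)(F)F)C=C1C[C@](C)(CO[Si](c2ccccc2)(c2ccccc2)C(C)(C)C)[C@H]1CCOCc1ccccc1
F3 | step 13 | 1-{(1R,2S,3S)-3-[(tert-butyldiphenylsilyloxy)methyl]-2-[(E)-5-chloro-3-methylpent-3-en-1-yl]-3-methylcyclobutyl}-2-(phenylsulfonyl)ethan-1-one | O=C(CS(=O)(=O)c1ccccc1)[C@@H]1C[C@](C)(CO[Si](c2ccccc2)(c2ccccc2)C(C)(C)C)[C@H]1CC/C(C)=C/CCl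
F4 | step 22 | (S)-1-(tert-butyldimethylsilyloxy)-2-methylbut-3-en-2-yl hydroperoxide | C=C[C@@](C)(CO[Si](C)(C)C(C)(C)C)OO
F5 | step 22 | (6S)-3-[(1S,4E,9R,11S)-4,11-dimethyl-8-methylidenebicyclo[7.2.0]undec-4-en-11-yl]-6-(hydroxymethyl)-6-methyl-3,6-dihydro-1,2-dioxin-3-ol (C3 as equilibrated) | C=C1CC/C=C(\C)CC[C@H]2[C@H]1C[C@]2(C)C1(O)C=C[C@@](C)(CO)OO1
F6 | step 25 | 4,5-epoxide of 35, (4S,5S) oxirane, both C1' epimers | C=C1CC[C@@H]2O[C@@]2(C)CC[C@H]2[C@H]1C[C@]2(C)C(OC)(C=C)OO[C@](C)(C=C)CO[Si](C)(C)C(C)(C)C
F7 | step 25 | 4,5-epoxide of 36, (4S,5S) oxirane, both C3 epimers of the dioxin | C=C1CC[C@@H]2O[C@@]2(C)CC[C@H]2[C@H]1C[C@]2(C)C1(OC)C=C[C@](C)(CO[Si](C)(C)C(C)(C)C)OO1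
F8 | step 25 | 4,5-epoxide of 37, (4S,5S) oxirane, both C3 epimers of the dioxin | C=C1CC[C@@H]2O[C@@]2(C)CC[C@H]2[C@H]1C[C@]2(C)C1(OC)C=C[C@](C)(CO)OO1
A1 | alternative 1 | tert-butyl({(3R,6R)-3-[(1S,4E,9R,11S)-4,11-dimethyl-8-methylidenebicyclo[7.2.0]undec-4-en-11-yl]-3-methoxy-6-methyl-3,6-dihydro-1,2-dioxin-6-yl}methoxy)dimethylsilane | C=C1CC/C=C(\C)CC[C@H]2[C@H]1C[C@]2(C)[C@@]1(OC)C=C[C@](C)(CO[Si](C)(C)C(C)(C)C)OO1
A2 | alternative 2 | (1S,4E,9R,11S)-11-[(tert-butyldimethylsilyloxy)methyl]-4,11-dimethyl-7-(phenylsulfonyl)bicyclo[7.2.0]undec-4-en-8-one (C7 undefined) | O=C1C(S(=O)(=O)c2ccccc2)C/C=C(\C)CC[C@H]2[C@H]1C[C@]2(C)CO[Si](C)(C)C(C)(C)C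
A3 | alternative 3 | (R)-2-(hydroxymethyl)-2-methylcyclobutan-1-one | O=C1CC[C@]1(C)CO
A4 | alternative 3 | 2-cyclopropylidenepropan-1-ol | CC(CO)=C1CC1
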